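**Assumption:** ring carbons are numbered as in germacranolides (C1 ketal carbon, C4 ether carbon, C8 ester carbon, C10 methyl-bearing carbon). The SMILES is read as 1S,4R,8S,10R, with the lactone oxygen trans to C4 on C5=C6 and an (E)-2-methylbut-2-enoate (tiglate) at O8.

## Retrosynthetic overview

1. Vernolide-B ⇐ a C6–C7-fused furan: singlet oxygen gives the 6-hydroxybutenolide, and dehydrative acetylation gives the ylidene butenolide and the 13-acetate. The C1 methyl ketal ⇐ MeOH addition to a bridgehead enol ether.
2. Ten-membered ring ⇐ C7–C8 closure by a Ni/Cr-catalysed addition of a 3-bromofuran C–Br to the C8 aldehyde (sets C8), then tigloylation.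
3. Oxygen bridge ⇐ Au-catalysed 5-endo cyclisation of the C4 hydroxyl onto a C1≡C2 alkyne.
4. Open chain ⇐ three pieces: alkyne 7 (C8–C10, C1, C2; C10 from (R)-but-3-yn-2-ol), chloro-epoxide linchpin 10 (C3–C5, C15; C4 from Sharpless epoxidation), bromofuran 14 (C6, C7, C11–C13).
5. Ring order: furan (bought) → 2,3-dihydrofuran (O-bridge) → ten-membered carbocycle → butenolide (from the furan).

## Route

### Alkyne fragment (C8–C10, C1, C2)

**Step 1**
Reactants: 1, (R)-but-3-yn-2-ol
Product: 2, (2R)-but-3-yn-2-yl methanesulfonate
Conditions: MsCl, Et3N, CH2Cl2, 0 °C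
Reagents that add atoms: methanesulfonyl chloride, CS(=O)(=O)Cl
Why: Standard O-sulfonylation; the C–O bond is untouched, so the configuration is retained.

**Step 2**
Reactants: 2, (2R)-but-3-yn-2-yl methanesulfonate; 3, methyl acetoacetate (2 equiv)
Product: 4, methyl (3R)-2-acetyl-3-methylpent-4-ynoate (C2 epimers)
Conditions: NaH, THF/DMF, 0 → 60 °C
Reagents that add atoms: none (both partners are reactants)
Why: SN2 alkylation of a soft β-keto ester enolate at the secondary propargylic mesylate goes with inversion and fixes the future C10 (the descriptor stays R only because the CIP priorities change).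

**Step 3**
Reactants: 4, methyl (3R)-2-acetyl-3-methylpent-4-ynoate
Product: 5, methyl (3R)-3-methylpent-4-ynoate
Conditions: NaOMe (cat.), MeOH, 65 °C
Reagents that add atoms: none
Why: Retro-Claisen alcoholysis (deacetylation) with catalytic methoxide removes the acetyl group as methyl acetate; the stereocentre is β to the ester and not enolisable.

**Step 4**
Reactants: 5, methyl (3R)-3-methylpent-4-ynoate
Product: 6, (3R)-3-methylpent-4-yn-1-ol
Conditions: LiAlH4, Et2O, 0 °C
Reagents that add atoms: none
Why: Hydride reduction of the ester to the primary alcohol (future C8).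

**Step 5**
Reactants: 6, (3R)-3-methylpent-4-yn-1-ol
Product: 7, triethyl{[(3R)-3-methylpent-4-yn-1-yl]oxy}silane
Conditions: TESCl, imidazole, CH2Cl2, 0 °C
Reagents that add atoms: chlorotriethylsilane, CC[Si](CC)(CC)Cl
Why: Silylation gives a base-stable primary TES ether that is later oxidised directly to the aldehyde.

### Epoxide linchpin (C3–C5, C15)

**Step 6**
Reactants: 8, 2-methylprop-2-en-1-ol
Product: 9, (R)-(2-methyloxiran-2-yl)methanol
Conditions: Ti(OiPr)4 (5 mol%), D-(−)-DIPT (6 mol%), t-BuOOH, 4 Å MS, CH2Cl2, −20 °C
Reagents that add atoms: tert-butyl hydroperoxide, CC(C)(C)OO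
Why: Sharpless asymmetric epoxidation; the D-(−)-tartrate delivers oxygen to the face that gives the R epoxy alcohol, which becomes C4 (about 90–95% ee).

**Step 7**
Reactants: 9, (R)-(2-methyloxiran-2-yl)methanol
Product: 10, (S)-2-(chloromethyl)-2-methyloxirane
Conditions: PPh3, CCl4, NaHCO3, reflux
Reagents that add atoms: carbon tetrachloride, ClC(Cl)(Cl)Cl
Why: Appel chlorination of the epoxy alcohol at the CH2OH carbon leaves the quaternary centre untouched (the descriptor changes only through CIP priorities).

### Furan fragment (C6, C7, C11–C13)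

**Step 8**
Reactants: 11, 3,4-dibromofuran
Product: 12, 4-bromofuran-3-carbaldehyde
Conditions: n-BuLi (1.0 equiv), Et2O, −78 °C; then DMF
Reagents that add atoms: N,N-dimethylformamide, CN(C)C=O
Why: Mono bromine–lithium exchange and formylation of the 3-furyllithium install C13.

**Step 9**
Reactants: 12, 4-bromofuran-3-carbaldehyde
Product: 13, (4-bromofuran-3-yl)methanol
Conditions: NaBH4, MeOH, 0 °C
Reagents that add atoms: none
Why: Borohydride reduction of the aldehyde.

**Step 10**
Reactants: 13, (4-bromofuran-3-yl)methanol
Product: 14, tert-butyl[(4-bromofuran-3-yl)methoxy]dimethylsilane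
Conditions: TBSCl, imidazole, DMF, rt
Reagents that add atoms: tert-butyldimethylsilyl chloride, CC(C)(C)[Si](C)(C)Cl
Why: Silylation gives a non-coordinating ether that survives lithiation and Swern conditions.

### Assembly

**Step 11**
Reactants: 14, tert-butyl[(4-bromofuran-3-yl)methoxy]dimethylsilane; 10, (S)-2-(chloromethyl)-2-methyloxirane
Product: 15, (2S)-1-[3-bromo-4-({[tert-butyl(dimethyl)silyl]oxy}methyl)furan-2-yl]-3-chloro-2-methylpropan-2-ol
Conditions: LDA, THF, −78 °C; then 10, BF3·OEt2 (excess), −78 °C
Reagents that add atoms: none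
Why: LDA deprotonates the furan α-position next to bromine, and the BF3-assisted furyllithium opens the epoxide at its CH2 terminus (C5–C6 bond); the neopentyl-type chloride is inert and the quaternary centre is not touched.

**Step 12**
Reactants: 15, the chlorohydrin
Product: 16, (2S)-2-{[3-bromo-4-({[tert-butyl(dimethyl)silyl]oxy}methyl)furan-2-yl]methyl}-2-methyloxirane
Conditions: NaH, THF, 0 °C → rt
Reagents that add atoms: none
Why: Intramolecular Williamson closure of the tertiary alkoxide onto CH2Cl re-forms an epoxide on the other arm (future C3) without touching the stereocentre.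

**Step 13**
Reactants: 7, triethyl{[(3R)-3-methylpent-4-yn-1-yl]oxy}silane; 16, the epoxide
Product: 17, (2R,6R)-1-[3-bromo-4-({[tert-butyl(dimethyl)silyl]oxy}methyl)furan-2-yl]-2,6-dimethyl-8-[(triethylsilyl)oxy]oct-4-yn-2-ol
Conditions: 7, n-BuLi, THF, −78 °C; BF3·OEt2; then 16, −78 °C
Reagents that add atoms: none
Why: Yamaguchi–Hirao alkynylation: the lithium acetylide/BF3 pair opens the 2,2-disubstituted epoxide at CH2 (C2–C3 bond) and frees the C4 tertiary alcohol with both stereocentres intact (C4 is now R by CIP).

**Step 14**
Reactants: 17, the alkynol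
Product: 18, (3R,7R)-8-[3-bromo-4-({[tert-butyl(dimethyl)silyl]oxy}methyl)furan-2-yl]-7-hydroxy-3,7-dimethyloct-4-ynal
Conditions: (COCl)2, DMSO, CH2Cl2, −78 → −40 °C; then Et3N
Reagents that add atoms: none
Why: Swern conditions convert a primary TES ether directly into the aldehyde, while the primary TBS ether, the tertiary alcohol and the alkyne are left alone.

**Step 15**
Reactants: 18, the alkynol aldehyde
Product: 19, (3R)-3-[(5R)-5-{[3-bromo-4-({[tert-butyl(dimethyl)silyl]oxy}methyl)furan-2-yl]methyl}-5-methyl-4,5-dihydrofuran-2-yl]butanal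
Conditions: Ph3PAuNTf2 (2 mol%), 4 Å MS, toluene, rt; Et3N quench, Et3N-deactivated silica
Reagents that add atoms: none
Why: Gold(I)-catalysed 5-endo-dig cycloisomerisation of the homopropargylic tertiary alcohol gives the 2,3-dihydrofuran, which fixes the ketone position at C1, forms the oxygen bridge and leaves C1 planar so that no ketal epimers arise before ring closure.

**Step 16**
Reactants: 19, the bromofuran aldehyde
Product: 20, (4R,8S,10R)-macrocyclic furyl carbinol: ten-membered carbocycle C1–C10 with the C1–O–C4 bridge as a 2,3-dihydrofuran (C1=C2), a furan fused at C6–C7 (furan O on C6, C12–H, CH2OTBS on C11), 4-Me, 10-Me, 8-OH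
Conditions: CrCl2 (15 mol%), chiral oxazoline–aryl sulfonamide ligand (Kishi type, 17 mol%; the enantiomer giving 8S), proton sponge, NiCl2·(2,9-dimethyl-1,10-phenanthroline) (5 mol%), Mn, Cp2ZrCl2, LiCl, MeCN, rt, slow addition of 19 (final 2 mM)
Reagents that add atoms: none
Why: Proposed new method: a catalytic, ligand-controlled Ni/Cr ring closure of a β-bromofuran onto a tethered aldehyde — Ni(0) inserts into the furyl C–Br bond, the furyl group passes to a Cr(III) centre bound to the chiral sulfonamide, and the furyl–Cr adds to the aldehyde through a ligand-defined six-coordinate transition state that overrides the weak bias of the remote C10 centre and gives 8S, while Cp2ZrCl2 releases the Cr alkoxide and Mn recycles Cr and Ni so that no acid or silyl chloride meets the enol ether; the closest known chemistry is the catalytic asymmetric Nozaki–Hiyama–Kishi coupling of alkenyl iodides (including macrocyclisations) and stoichiometric NHK closures of bromofuran aldehydes to furanophanes, neither shown for a 3-bromofuran under ligand control in a ten-membered ring.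

**Step 17**
Reactants: 20, the macrocyclic alcohol; 21, tiglic acid [(E)-2-methylbut-2-enoic acid]
Product: 22, the 8-O-tiglate of 20
Conditions: 21, 2,4,6-trichlorobenzoyl chloride, Et3N, THF; then 20, DMAP, toluene, rt
Reagents that add atoms: none (tiglic acid is a reactant)
Why: Yamaguchi esterification acylates the secondary alcohol with retention at C8 under basic conditions that spare the enol ether.

**Step 18**
Reactants: 22, the enol ether tiglate
Product: 23, (1S,4R,8S,10R)-1-methoxy-1,4-epoxy macrocycle with the C6–C7-fused furan, free 13-OH and 8-O-tiglate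
Conditions: CSA (10 mol%), MeOH/CH2Cl2, 0 °C → rt
Reagents that add atoms: methanol, CO
Why: Acid-catalysed Markovnikov addition of MeOH to the bridgehead enol ether goes through the C1 oxocarbenium, which can only be captured from the face outside the carbon bridge, so C1 is set as S (OMe cis to the C4 methyl); the same conditions cleave the primary TBS ether.

**Step 19**
Reactants: 23, the furan ketal
Product: 24, the 6-hydroxybutenolide [5-hydroxy-2(5H)-furanone: C12=O, C11 bearing CH2OH, C7=C11, C6(OH); C6 epimers]
Conditions: O2, hν (visible), tetraphenylporphyrin (cat.), i-Pr2NEt, CH2Cl2, −78 °C → rt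
Reagents that add atoms: dioxygen, O=O
Why: Singlet-oxygen [4+2] addition to the trisubstituted furan, then base-induced Kornblum–DeLaMare opening at the only hydrogen-bearing α-carbon (C12), puts the carbonyl at C12 and the hydroxyl at C6; the electron-poor tiglate alkene reacts far more slowly.

**Step 20**
Reactants: 24, the 6-hydroxybutenolide
Product: 25, Vernolide-B
Conditions: Ac2O, pyridine, DMAP (cat.), CH2Cl2, 0 °C → rt; then Et3N, rt
Reagents that add atoms: acetic anhydride, CC(=O)OC(C)=O
Why: Acetylation of 13-OH and of the 6-OH pseudo-acid, then elimination of the C6 acetate toward C5 (the only neighbouring C–H), gives the γ-ylidene butenolide; the oxygen-bridged ring should favour the isomer with C4 and C7 cis on C5=C6, though this geometry is a prediction, not a certainty.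

## Compound list

1 | (R)-but-3-yn-2-ol | C#C[C@@H](C)O | starting material
2 | (2R)-but-3-yn-2-yl methanesulfonate | C#C[C@@H](C)OS(C)(=O)=O | intermediate
3 | methyl acetoacetate | CC(=O)CC(=O)OC | starting material
4 | methyl (3R)-2-acetyl-3-methylpent-4-ynoate | C#C[C@H](C)C(C(C)=O)C(=O)OC | intermediate
5 | methyl (3R)-3-methylpent-4-ynoate | C#C[C@H](C)CC(=O)OC | intermediate
6 | (3R)-3-methylpent-4-yn-1-ol | C#C[C@H](C)CCO | intermediate
7 | triethyl{[(3R)-3-methylpent-4-yn-1-yl]oxy}silane | C#C[C@H](C)CCO[Si](CC)(CC)CC | intermediate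
8 | 2-methylprop-2-en-1-ol | C=C(C)CO | starting material
9 | (R)-(2-methyloxiran-2-yl)methanol | C[C@@]1(CO)CO1 | intermediate
10 | (S)-2-(chloromethyl)-2-methyloxirane | C[C@@]1(CCl)CO1 | intermediate
11 | 3,4-dibromofuran | Brc1cocc1Br | starting material
12 | 4-bromofuran-3-carbaldehyde | O=Cc1cocc1Br | intermediate
13 | (4-bromofuran-3-yl)methanol | OCc1cocc1Br | intermediate
14 | tert-butyl[(4-bromofuran-3-yl)methoxy]dimethylsilane | CC(C)(C)[Si](C)(C)OCc1cocc1Br | intermediate
15 | (2S)-1-[3-bromo-4-(TBSO-methyl)furan-2-yl]-3-chloro-2-methylpropan-2-ol | C[C@@](O)(CCl)Cc1occ(CO[Si](C)(C)C(C)(C)C)c1Br | intermediate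
16 | (2S)-2-{[3-bromo-4-(TBSO-methyl)furan-2-yl]methyl}-2-methyloxirane | C[C@]1(Cc2occ(CO[Si](C)(C)C(C)(C)C)c2Br)CO1 | intermediate
17 | (2R,6R)-1-[3-bromo-4-(TBSO-methyl)furan-2-yl]-2,6-dimethyl-8-(triethylsilyloxy)oct-4-yn-2-ol | C[C@](O)(Cc1occ(CO[Si](C)(C)C(C)(C)C)c1Br)CC#C[C@H](C)CCO[Si](CC)(CC)CC | intermediate
18 | (3R,7R)-8-[3-bromo-4-(TBSO-methyl)furan-2-yl]-7-hydroxy-3,7-dimethyloct-4-ynal | C[C@](O)(Cc1occ(CO[Si](C)(C)C(C)(C)C)c1Br)CC#C[C@H](C)CC=O | intermediate
19 | (3R)-3-[(5R)-5-{[3-bromo-4-(TBSO-methyl)furan-2-yl]methyl}-5-methyl-4,5-dihydrofuran-2-yl]butanal | C[C@]1(Cc2occ(CO[Si](C)(C)C(C)(C)C)c2Br)CC=C(O1)[C@H](C)CC=O | intermediate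
20 | (4R,8S,10R)-macrocyclic furyl carbinol (1,4-O-bridged C1=C2 enol ether, C6–C7-fused furan, 13-OTBS, 8-OH) | C[C@]12Cc3occ(CO[Si](C)(C)C(C)(C)C)c3[C@@H](O)C[C@@H](C)C(=CC1)O2 | intermediate
21 | tiglic acid, (E)-2-methylbut-2-enoic acid | C/C=C(\C)C(=O)O | starting material
22 | 8-O-tiglate of 20 | C[C@]12Cc3occ(CO[Si](C)(C)C(C)(C)C)c3[C@@H](OC(=O)/C(C)=C/C)C[C@@H](C)C(=CC1)O2 | intermediate
23 | (1S,4R,8S,10R)-1-methoxy-1,4-epoxy furan macrocycle, 13-OH, 8-O-tiglate | C[C@]12Cc3occ(CO)c3[C@@H](OC(=O)/C(C)=C/C)C[C@@H](C)[C@](OC)(CC1)O2 | intermediate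
24 | 6-hydroxybutenolide (C6 epimers), 13-OH, 8-O-tiglate, 1-OMe ketal | C[C@]12CC3(O)OC(=O)C(CO)=C3[C@@H](OC(=O)/C(C)=C/C)C[C@@H](C)[C@](OC)(CC1)O2 | intermediate
25 | Vernolide-B | C[C@]12/C=C3/OC(=O)C(COC(C)=O)=C3[C@@H](OC(=O)/C(C)=C/C)C[C@@H](C)[C@](OC)(CC1)O2 | target

## Summary

**Total steps:** 20.

**Longest linear sequence:** 13 steps (1–5 then 13–20; equally 8–12 then 13–20).

**Steps most likely to fail, with fallbacks**

1. **Step 16 (proposed Ni/Cr ring closure).** The furyl C–Br bond may add to nickel too slowly, the substrate may oligomerise, or the wrong C8 epimer may form. Fallback with known chemistry: exchange Br for I on 17 (CuI, NaI, diamine; aromatic Finkelstein), repeat steps 14–15, and close the ring with stoichiometric CrCl2/NiCl2 (classical NHK, as used for bromofuran aldehyde furanophane closures). Then set 8S by Dess–Martin oxidation to the C8 ketone and CBS reduction, so that C8 is set by a reagent-controlled ketone reduction and not in the ring closure.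

2. **Step 15 (gold cyclisation to the acid-labile enol ether aldehyde).** A competing furan–alkyne or aldehyde–alkyne gold pathway, or hydrolysis of 19, could erode the yield. Fallback: run the gold cyclisation on 17 in MeOH to give the C1 methyl ketal (both anomers), then do step 14 and separate the anomers. Close the ring on the anomer with C10 and C5 cis, and recycle the other by PPTS/MeOH equilibration. This replaces the planar enol ether by an sp3 ketal before ring closure; step 18 then only removes the TBS group.

3. **Step 20 (one-pot acetylation and dehydration).** The C6 acetate may not eliminate cleanly, the 13-acetate is prone to SN2′ loss under base, and the C5=C6 geometry is not guaranteed. Fallback: keep the 13-O-TBS group through step 18 (PPTS in place of CSA) and dehydrate the 6-hydroxybutenolide separately with Burgess reagent or MsCl/Et3N. If the alkene is formed as a mixture, equilibrate it photochemically with catalytic I2, then remove the TBS group with HF·pyridine and acetylate with Ac2O/pyridine as the last step.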